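**Strategy.** The cyclopentane of the iridolactone is cut at C4a–C5 and C6–C7 (cyclopenta[c]pyran numbering). C4a is β to the lactone carbonyl C1 through C7a, and C7 is a tertiary carbinol on C7a, so C4a–C7a–C7 is read as an alkylidene β-keto lactone and C5–C6 as acetaldehyde. In one flask a chiral secondary amine joins C5 to C4a (enamine Michael addition) and a carbene catalyst joins C6 to C7 (crossed benzoin). The precursor is a 3-acyl-5,6-dihydropyran-2-one whose future C4 is masked as a dimethyl ketal. Directed reduction, methylenation and a final esterification with the separately made guaiane acid finish the route.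

Key step: step 14

Remark (assumption on the chemistry): the (S)-configured prolinol silyl ether is assumed, by analogy with its additions of acetaldehyde to nitroalkenes, to attack the face of C4 in 24 that gives the R centre (future C4a); if the sense proves opposite, the (R)-catalyst is used.

**Guaiane acid (steps 1–11)**

Step 1
Reactants: 1 (R)-pulegone
Product: 3 methyl (5R)-5-methyl-2-(propan-2-ylidene)cyclopentane-1-carboxylate (C1 epimers), via pulegone dibromide 2 (not isolated)
Conditions: Br2, AcOH, 0 °C; then NaOMe, MeOH, reflux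
Reagents that add atoms: sodium methoxide, C[O-].[Na+]
Why: Bromination of the enone alkene followed by Favorskii rearrangement (cyclopropanone, methoxide opening, loss of the second bromide) should contract the ring without touching the methyl-bearing centre.

Step 2
Reactants: 3 methyl (5R)-5-methyl-2-(propan-2-ylidene)cyclopentane-1-carboxylate
Product: 4 methyl (2R)-2-methyl-5-oxocyclopentane-1-carboxylate
Conditions: O3, CH2Cl2/MeOH, −78 °C; then Me2S
Reagents that add atoms: ozone, [O-][O+]=O
Why: Ozonolysis of the isopropylidene group should give the β-keto ester, the stereocentre being untouched.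

Step 3
Reactants: 4 methyl (2R)-2-methyl-5-oxocyclopentane-1-carboxylate
Product: 5 methyl (5R)-5-methyl-2-[(trifluoromethanesulfonyl)oxy]cyclopent-1-ene-1-carboxylate
Conditions: Tf2O, iPr2NEt, CH2Cl2, −78 °C
Reagents that add atoms: trifluoromethanesulfonic anhydride, O=S(=O)(OS(=O)(=O)C(F)(F)F)C(F)(F)F
Why: O-Sulfonylation of the β-keto ester enol (enol triflate formation) should fix the tetrasubstituted alkene next to the methyl-bearing centre.

Step 4
Reactants: 5 the enol triflate; 6 (2-tert-butoxy-2-oxoethyl)zinc bromide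
Product: 7 methyl (5R)-2-(2-tert-butoxy-2-oxoethyl)-5-methylcyclopent-1-ene-1-carboxylate
Conditions: Pd(PPh3)4 (5 mol%), THF, 60 °C
Reagents that add atoms: none
Why: Negishi coupling of the electron-poor vinyl triflate with the Reformatsky zinc enolate should install the acetate arm (future C10 and the carboxyl carbon).

Step 5
Reactants: 7 the cyclopentene diester
Product: 8 methyl (1R,2R,5R)-2-(2-tert-butoxy-2-oxoethyl)-5-methylcyclopentane-1-carboxylate (all three substituents cis)
Conditions: H2 (50 bar), Rh/Al2O3 (5 wt% Rh), EtOAc, rt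
Reagents that add atoms: none
Why: Heterogeneous syn-hydrogenation of the tetrasubstituted enoate from the face opposite the allylic methyl group should set both new centres (1R,2R), leaving all three substituents cis.

Step 6
Reactants: 8 the all-cis diester
Product: 9 tert-butyl 2-[(1R,2R,3R)-2-(hydroxymethyl)-3-methylcyclopentyl]acetate
Conditions: LiBH4, THF, 0 °C to rt
Reagents that add atoms: none
Why: LiBH4 should reduce the methyl ester chemoselectively in the presence of the hindered tert-butyl ester.

Step 7
Reactants: 9 the primary alcohol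
Product: 10 tert-butyl 2-[(1R,2R,3R)-2-(iodomethyl)-3-methylcyclopentyl]acetate
Conditions: I2, PPh3, imidazole, CH2Cl2, 0 °C
Reagents that add atoms: iodine, II
Why: Appel-type iodination (SN2 by iodide on the alkoxyphosphonium ion) should convert the primary alcohol into the iodide.

Step 8
Reactants: 10 the iodide; 11 2-bromo-3-methylbut-1-ene
Product: 13 tert-butyl 2-[(1R,2R,3R)-3-methyl-2-(3-methyl-2-methylidenebutyl)cyclopentyl]acetate, via alkenyl Grignard reagent 12 (not isolated)
Conditions: Mg, THF, rt (11 to 12); then 10, CuBr·SMe2 (10 mol%), THF, −30 to 0 °C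
Reagents that add atoms: none
Why: Copper-catalysed Kumada-type sp3–sp2 coupling of the primary iodide with the alkenyl Grignard reagent should form the C6–C7 bond while the tert-butyl ester survives at low temperature.

Step 9
Reactants: 13 the tert-butyl ester; 14 acrolein
Product: 17 tert-butyl (2E)-2-[(1S,2R,3R)-3-methyl-2-(3-methyl-2-methylidenebutyl)cyclopentyl]penta-2,4-dienoate, via aldol adduct 15 (not isolated), via allylic mesylate 16 (not isolated)
Conditions: LDA (commercial solution), THF, −78 °C; acrolein; MsCl, −78 to 0 °C; DBU, rt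
Reagents that add atoms: none
Why: Aldol 1,2-addition of the ester enolate to acrolein, mesylation and E1cB elimination should give the conjugated dienoate, the favoured E isomer placing the ring cis to the vinyl group as the ring closure requires.

Step 10
Reactants: 17 the trienyl ester
Product: 18 tert-butyl (1R,3aS,8aR)-1-methyl-7-(propan-2-yl)-1,2,3,3a,8,8a-hexahydroazulene-4-carboxylate
Conditions: second-generation Hoveyda–Grubbs catalyst (5 mol%), toluene (2 mM), 80 °C
Reagents that add atoms: none
Why: Ring-closing metathesis between the terminal vinyl group and the 1,1-disubstituted alkene should close the seven-membered ring as the trisubstituted conjugated diene with loss of ethene.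

Step 11
Reactants: 18 the tert-butyl dienoate
Product: 19 (1R,3aS,8aR)-1-methyl-7-(propan-2-yl)-1,2,3,3a,8,8a-hexahydroazulene-4-carboxylic acid
Conditions: TFA/CH2Cl2 (1:4), 0 °C
Reagents that add atoms: none
Why: Acidolysis of the tert-butyl ester (loss of 2-methylpropene) should free the acid without touching the electron-poor diene.

**Iridolactone (steps 12–17) and coupling (step 18)**

Step 12
Reactants: 20 2,2-dimethoxypropane-1,3-diol; 21 ethyl 4-(benzyloxy)-3-oxobutanoate
Product: 22 3-hydroxy-2,2-dimethoxypropyl 4-(benzyloxy)-3-oxobutanoate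
Conditions: 20 (4 equiv), DMAP (0.2 equiv), toluene, reflux, 4 Å MS
Reagents that add atoms: none
Why: DMAP-promoted transesterification of the β-keto ester with an excess of the symmetrical diol should give the mono-ester.

Step 13
Reactants: 22 the hydroxy β-keto ester
Product: 24 3-[(benzyloxy)acetyl]-5,5-dimethoxy-5,6-dihydro-2H-pyran-2-one, via keto aldehyde 23 (not isolated)
Conditions: TEMPO (10 mol%), PhI(OAc)2, CH2Cl2, rt; then piperidine (20 mol%), 4 Å MS, rt
Reagents that add atoms: none
Why: Oxoammonium oxidation of the primary alcohol and intramolecular Knoevenagel condensation should close the unsaturated six-membered lactone, whose ketal carbon carries no hydrogen so the alkene cannot migrate.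

Step 14
Reactants: 24 the alkylidene β-keto lactone; 25 acetaldehyde
Product: 27 (4aR,7S,7aR)-7-[(benzyloxy)methyl]-7-hydroxy-4,4-dimethoxyhexahydrocyclopenta[c]pyran-1,6-dione (cis-fused, 7-OH cis to the lactone carbonyl), via Michael adduct 26 (not isolated)
Conditions: (S)-α,α-diphenylprolinol trimethylsilyl ether (20 mol%), 2-(pentafluorophenyl)-6,7-dihydro-5H-pyrrolo[2,1-c][1,2,4]triazol-2-ium tetrafluoroborate (10 mol%), NaOAc (10 mol%), acetaldehyde (5 equiv), CHCl3, 0 °C to rt
Reagents that add atoms: none
Why: Acetaldehyde forms an enamine with the prolinol ether, whose α-carbon (future C5) adds to the β-carbon C4 of the doubly activated, geometry-locked acceptor 24 (C5–C4a bond), the diaryl(silyloxy)methyl group selecting the face so that C4a should be R; hydrolysis releases aldehyde 26. The triazolylidene then adds to that aldehyde and the Breslow intermediate attacks the α-benzyloxy ketone in a 5-exo-trig closure (C6–C7 bond) before the carbene is expelled. This is an amine/carbene relay, formally a [3+2] annulation, of the known enamine Michael–crossed benzoin type between aliphatic aldehydes and activated enones. C7a lies between two carbonyl groups in 26 and epimerises freely, so the ring fusion should settle cis, and the reversible benzoin step should place CH2OBn on the convex face with the C7 hydroxyl hydrogen-bonded to the lactone carbonyl (7S). The step needs 1,4- over 1,2-addition and crossed over homo-benzoin: the quaternary ketal leaves C4 as the only electrophilic alkene carbon, and acetoin formation from excess acetaldehyde is reversible.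

Step 15
Reactants: 27 the benzyl ether ketal
Product: 28 (4aR,7S,7aR)-7-hydroxy-7-(hydroxymethyl)tetrahydrocyclopenta[c]pyran-1,4,6(3H,4aH,5H)-trione
Conditions: H2 (1 atm), Pd/C (10 wt%), THF/2 M aq. HCl (5:1), rt
Reagents that add atoms: water, O
Why: Acid-assisted hydrogenolysis of the benzyl ether and hydrolysis of the dimethyl ketal in the same medium should free the primary alcohol and the C4 ketone without altering a stereocentre.

Step 16
Reactants: 28 the hydroxy trione
Product: 29 (4aR,6S,7S,7aR)-6,7-dihydroxy-7-(hydroxymethyl)tetrahydrocyclopenta[c]pyran-1,4(3H,4aH)-dione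
Conditions: Me4NBH(OAc)3, MeCN/AcOH (1:1), −30 °C
Reagents that add atoms: none
Why: In this Evans–Saksena hydroxyl-directed reduction the primary hydroxyl on the convex face should bind boron and deliver hydride to the same face of the C6 ketone, making the new hydroxyl cis to the C7 hydroxyl (6S), while the C4 ketone, lacking a directing hydroxyl, is not reduced.

Step 17
Reactants: 29 the keto triol
Product: 30 (4aR,6S,7S,7aR)-6,7-dihydroxy-7-(hydroxymethyl)-4-methylidenehexahydrocyclopenta[c]pyran-1(3H)-one
Conditions: Zn, CH2Br2, TiCl4, THF (pre-formed reagent, excess); then 29, CH2Cl2, 0 °C to rt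
Reagents that add atoms: dibromomethane, BrCBr
Why: Takai–Lombardo methylenation with the non-basic gem-dizinc/titanium reagent should convert the ketone into the exocyclic alkene without attacking the lactone or epimerising C4a, free hydroxyls being tolerated with excess reagent.

Step 18
Reactants: 19 the guaiane acid; 30 the triol lactone
Product: 32 nardostachysin, [(4aR,6S,7S,7aR)-6,7-dihydroxy-4-methylidene-1-oxooctahydrocyclopenta[c]pyran-7-yl]methyl (1R,3aS,8aR)-1-methyl-7-(propan-2-yl)-1,2,3,3a,8,8a-hexahydroazulene-4-carboxylate, via mixed anhydride 31 (not isolated)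
Conditions: 2,4,6-trichlorobenzoyl chloride, Et3N, THF, rt; then 30, DMAP, toluene, 0 °C
Reagents that add atoms: none
Why: In this Yamaguchi esterification the mixed anhydride should acylate the primary hydroxyl in preference to the hindered secondary and tertiary ones, giving the target.

**Compound list**

1 | (R)-pulegone, (5R)-5-methyl-2-(propan-2-ylidene)cyclohexan-1-one | C[C@@H]1CCC(=C(C)C)C(=O)C1 | starting material
2 | (5R)-2-bromo-2-(2-bromopropan-2-yl)-5-methylcyclohexan-1-one (C2 epimers) | C[C@@H]1CCC(Br)(C(C)(C)Br)C(=O)C1 | intermediate (not isolated)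
3 | methyl (5R)-5-methyl-2-(propan-2-ylidene)cyclopentane-1-carboxylate | COC(=O)C1[C@H](C)CCC1=C(C)C | intermediate
4 | methyl (2R)-2-methyl-5-oxocyclopentane-1-carboxylate | COC(=O)C1[C@H](C)CCC1=O | intermediate
5 | methyl (5R)-5-methyl-2-[(trifluoromethanesulfonyl)oxy]cyclopent-1-ene-1-carboxylate | COC(=O)C1=C(OS(=O)(=O)C(F)(F)F)CC[C@H]1C | intermediate
6 | (2-tert-butoxy-2-oxoethyl)zinc bromide | CC(C)(C)OC(=O)C[Zn]Br | starting material
7 | methyl (5R)-2-(2-tert-butoxy-2-oxoethyl)-5-methylcyclopent-1-ene-1-carboxylate | COC(=O)C1=C(CC(=O)OC(C)(C)C)CC[C@H]1C | intermediate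
8 | methyl (1R,2R,5R)-2-(2-tert-butoxy-2-oxoethyl)-5-methylcyclopentane-1-carboxylate | COC(=O)[C@@H]1[C@H](C)CC[C@@H]1CC(=O)OC(C)(C)C | intermediate
9 | tert-butyl 2-[(1R,2R,3R)-2-(hydroxymethyl)-3-methylcyclopentyl]acetate | OC[C@@H]1[C@H](C)CC[C@@H]1CC(=O)OC(C)(C)C | intermediate
10 | tert-butyl 2-[(1R,2R,3R)-2-(iodomethyl)-3-methylcyclopentyl]acetate | IC[C@@H]1[C@H](C)CC[C@@H]1CC(=O)OC(C)(C)C | intermediate
11 | 2-bromo-3-methylbut-1-ene | C=C(Br)C(C)C | starting material
12 | (3-methylbut-1-en-2-yl)magnesium bromide | C=C([Mg]Br)C(C)C | intermediate (not isolated)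
13 | tert-butyl 2-[(1R,2R,3R)-3-methyl-2-(3-methyl-2-methylidenebutyl)cyclopentyl]acetate | C=C(C(C)C)C[C@@H]1[C@H](C)CC[C@@H]1CC(=O)OC(C)(C)C | intermediate
14 | acrolein | C=CC=O | starting material
15 | tert-butyl 3-hydroxy-2-[(2R,3R)-3-methyl-2-(3-methyl-2-methylidenebutyl)cyclopentyl]pent-4-enoate (ring C1 as in 13; side-chain diastereomers) | C=C(C(C)C)C[C@@H]1[C@H](C)CC[C@@H]1C(C(O)C=C)C(=O)OC(C)(C)C | intermediate (not isolated)
16 | the corresponding 3-(methanesulfonyloxy) ester | C=C(C(C)C)C[C@@H]1[C@H](C)CC[C@@H]1C(C(OS(C)(=O)=O)C=C)C(=O)OC(C)(C)C | intermediate (not isolated)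
17 | tert-butyl (2E)-2-[(1S,2R,3R)-3-methyl-2-(3-methyl-2-methylidenebutyl)cyclopentyl]penta-2,4-dienoate | C=C(C(C)C)C[C@@H]1[C@H](C)CC[C@@H]1/C(C(=O)OC(C)(C)C)=C\C=C | intermediate
18 | tert-butyl (1R,3aS,8aR)-1-methyl-7-(propan-2-yl)-1,2,3,3a,8,8a-hexahydroazulene-4-carboxylate | CC(C)(C)OC(=O)C1=CC=C(C(C)C)C[C@@H]2[C@H](C)CC[C@H]12 | intermediate
19 | (1R,3aS,8aR)-1-methyl-7-(propan-2-yl)-1,2,3,3a,8,8a-hexahydroazulene-4-carboxylic acid | OC(=O)C1=CC=C(C(C)C)C[C@@H]2[C@H](C)CC[C@H]12 | intermediate
20 | 2,2-dimethoxypropane-1,3-diol | COC(CO)(CO)OC | starting material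
21 | ethyl 4-(benzyloxy)-3-oxobutanoate | CCOC(=O)CC(=O)COCc1ccccc1 | starting material
22 | 3-hydroxy-2,2-dimethoxypropyl 4-(benzyloxy)-3-oxobutanoate | COC(CO)(OC)COC(=O)CC(=O)COCc1ccccc1 | intermediate
23 | 2,2-dimethoxy-3-oxopropyl 4-(benzyloxy)-3-oxobutanoate | COC(C=O)(OC)COC(=O)CC(=O)COCc1ccccc1 | intermediate (not isolated)
24 | 3-[(benzyloxy)acetyl]-5,5-dimethoxy-5,6-dihydro-2H-pyran-2-one | COC1(OC)COC(=O)C(=C1)C(=O)COCc1ccccc1 | intermediate
25 | acetaldehyde | CC=O | starting material
26 | {(4R)-3-[(benzyloxy)acetyl]-5,5-dimethoxy-2-oxooxan-4-yl}acetaldehyde (C3 epimers and enol) | COC1(OC)COC(=O)C(C(=O)COCc2ccccc2)[C@H]1CC=O | intermediate (not isolated)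
27 | (4aR,7S,7aR)-7-[(benzyloxy)methyl]-7-hydroxy-4,4-dimethoxyhexahydrocyclopenta[c]pyran-1,6-dione | COC1(OC)COC(=O)[C@@H]2[C@H]1CC(=O)[C@@]2(O)COCc1ccccc1 | intermediate
28 | (4aR,7S,7aR)-7-hydroxy-7-(hydroxymethyl)tetrahydrocyclopenta[c]pyran-1,4,6(3H,4aH,5H)-trione | O=C1COC(=O)[C@@H]2[C@H]1CC(=O)[C@@]2(O)CO | intermediate
29 | (4aR,6S,7S,7aR)-6,7-dihydroxy-7-(hydroxymethyl)tetrahydrocyclopenta[c]pyran-1,4(3H,4aH)-dione | O=C1COC(=O)[C@@H]2[C@H]1C[C@H](O)[C@@]2(O)CO | intermediate
30 | (4aR,6S,7S,7aR)-6,7-dihydroxy-7-(hydroxymethyl)-4-methylidenehexahydrocyclopenta[c]pyran-1(3H)-one | C=C1COC(=O)[C@@H]2[C@H]1C[C@H](O)[C@@]2(O)CO | intermediate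
31 | (1R,3aS,8aR)-1-methyl-7-(propan-2-yl)-1,2,3,3a,8,8a-hexahydroazulene-4-carboxylic 2,4,6-trichlorobenzoic anhydride | O=C(OC(=O)c1c(Cl)cc(Cl)cc1Cl)C1=CC=C(C(C)C)C[C@@H]2[C@H](C)CC[C@H]12 | intermediate (not isolated)
32 | nardostachysin | C=C1COC(=O)[C@@H]2[C@H]1C[C@H](O)[C@@]2(O)COC(=O)C1=CC=C(C(C)C)C[C@@H]2[C@H](C)CC[C@H]12 | target

**Step count and risks**

Total steps: 18. Longest linear sequence: 12 (steps 1–11, then 18); the iridolactone branch is steps 12–17.

Steps most likely to fail:

1. Step 14 (key step). Acetaldehyde may self-condense under the two catalysts, the carbene may add to the acceptor, or control at C7 may be weak.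

2. Step 17. Zinc may reductively cleave the C3–O bond next to the ketone, or the triol may sequester the titanium reagent. Fallback, from 29: add (trimethylsilyl)methylmagnesium chloride with CeCl3 (excess, THF, −78 °C) to the ketone to give the β-hydroxysilane (4aR,6S,7S,7aR)-4,6,7-trihydroxy-7-(hydroxymethyl)-4-[(trimethylsilyl)methyl]hexahydrocyclopenta[c]pyran-1(3H)-one F1 (C4 epimers). Peterson elimination with aqueous HF in MeCN returns to the route at 30.

3. Step 5. The tetrasubstituted enoate may hydrogenate slowly, the double bond may migrate and erode the methyl stereocentre, or facial selectivity may be poor. Fallback, from 5: reduce the ester with DIBAL-H (CH2Cl2, −78 °C) to (3R)-2-(hydroxymethyl)-3-methylcyclopent-1-en-1-yl trifluoromethanesulfonate F2. Couple F2 with 6 (Pd(PPh3)4, THF) to give tert-butyl 2-[(3R)-2-(hydroxymethyl)-3-methylcyclopent-1-en-1-yl]acetate F3. Hydrogenate F3 with the hydroxyl-binding homogeneous catalyst [Ir(cod)(PCy3)(py)]PF6 (H2, CH2Cl2), again from the face opposite the methyl group; this returns to the route at 9.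

**Further compounds**

F1 | step 17 | (4aR,6S,7S,7aR)-4,6,7-trihydroxy-7-(hydroxymethyl)-4-[(trimethylsilyl)methyl]hexahydrocyclopenta[c]pyran-1(3H)-one | C[Si](C)(C)CC1(O)COC(=O)[C@@H]2[C@H]1C[C@H](O)[C@@]2(O)CO
F2 | step 5 | (3R)-2-(hydroxymethyl)-3-methylcyclopent-1-en-1-yl trifluoromethanesulfonate | OCC1=C(OS(=O)(=O)C(F)(F)F)CC[C@H]1C
F3 | step 5 | tert-butyl 2-[(3R)-2-(hydroxymethyl)-3-methylcyclopent-1-en-1-yl]acetate | OCC1=C(CC(=O)OC(C)(C)C)CC[C@H]1C
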